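**Plan**
1. The target is a trans-decalin (ring A C1–C5/C10, ring B C5–C10) with C4 (axial Me, equatorial CO2Me), equatorial C6–OAc, exocyclic C8=C17 and an (E)-dienyl chain on C9. Retrosynthesis first removes the acetate, the C14=C15 and C12=C13 alkenes and the C18 oxidation level.
2. The C9–C10 and C4–C5 bonds are then cut together, which opens both rings to an acyclic epoxy diene allylsilane. This chain is cut further at C9–C11/C8–C17, C6–C7, C5–C6/C10–C20 and C2–C3.
3. Forward, the chain is built linearly from (R)-2-methylglycidol. Ring A (C4–C5) and then ring B (C9–C10) arise in one cation–olefin cascade.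
4. The feature that allows this is the 1,5-diene array C5=C10 / C8=C9 behind an electrophilic C4, with the C18 oxygen on C4 (as the oxirane C4–O–C18) and the C6 oxygen allylic to the central alkene.
5. C4 comes from the glycidol stereocentre (inversion on ring closure) and C6 from a catalyst-controlled propargylation. C5, C10 and C9 follow from C6 (allylic strain), the E alkene and the allylsilane geometry through a chair–chair transition state.

Key step: step 11

Remark: the SMILES is read as C4 methyl axial and cis to the C10 methyl, C4 ester and C6 acetate equatorial; (R)-2-methylglycidol and the other building blocks are taken as commercial.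

Step 1
Reactants: 1 (R)-2-methylglycidol
Product: 2 triethyl{[(2S)-2-methyloxiran-2-yl]methoxy}silane
Conditions: TESCl, imidazole, CH2Cl2, 0 °C
Reagents that add atoms: chlorotriethylsilane CC[Si](Cl)(CC)CC
Why: Imidazole-mediated silylation protects the future C18 oxygen as a primary TES ether that can later be removed beside a secondary TBS ether; the stereocentre is not touched (the descriptor changes only through priorities).

Step 2
Reactants: 2 triethyl{[(2S)-2-methyloxiran-2-yl]methoxy}silane; 3 (4-bromobut-1-yn-1-yl)trimethylsilane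
Product: 5 (2S)-2-methyl-1-[(triethylsilyl)oxy]-7-(trimethylsilyl)hept-6-yn-2-ol, via Grignard reagent 4 (not isolated)
Conditions: Mg, THF (3 to 4); then 2, CuI (10 mol %), THF, −30 → 0 °C; aq. NH4Cl
Reagents that add atoms: none
Why: Copper-catalysed Grignard opening of the 2,2-disubstituted oxirane should occur by SN2 attack at the unhindered CH2, forming C2–C3 and leaving the quaternary carbinol carbon (future C4) intact.

Step 3
Reactants: 5 (2S)-2-methyl-1-[(triethylsilyl)oxy]-7-(trimethylsilyl)hept-6-yn-2-ol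
Product: 6 (2S)-2-methyl-1-[(triethylsilyl)oxy]hept-6-yn-2-ol
Conditions: K2CO3 (0.3 equiv), MeOH, 0 °C → rt, short reaction time
Reagents that add atoms: none
Why: Base-mediated methanolysis should remove the alkynyl silyl group, which is far more labile than the primary TES ether under brief treatment.

Step 4
Reactants: 6 (2S)-2-methyl-1-[(triethylsilyl)oxy]hept-6-yn-2-ol
Product: 8 (2E,7S)-3,7-dimethyl-8-[(triethylsilyl)oxy]oct-2-ene-1,7-diol, via alkenyldimethylalane 7 (not isolated)
Conditions: AlMe3 (3.5 equiv), Cp2ZrCl2 (0.25 equiv), CH2Cl2, 0 °C → rt; then (CH2O)n, 0 °C → rt; aq. Rochelle salt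
Reagents that add atoms: trimethylaluminium C[Al](C)C; formaldehyde (as paraformaldehyde) C=O
Why: Negishi carboalumination adds methyl and aluminium syn and regioselectively across the terminal alkyne, and trapping of the alkenylalane with formaldehyde should give the E-trisubstituted allylic alcohol (C10=C5 with the C20 methyl and C6).

Step 5
Reactants: 8 (2E,7S)-3,7-dimethyl-8-[(triethylsilyl)oxy]oct-2-ene-1,7-diol
Product: 9 (2E,7S)-7-hydroxy-3,7-dimethyl-8-[(triethylsilyl)oxy]oct-2-enal
Conditions: MnO2 (excess), CH2Cl2, rt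
Reagents that add atoms: none
Why: MnO2 oxidises only the allylic alcohol, so the tertiary alcohol, the TES ether and the E geometry should be retained.

Step 6
Reactants: 9 (2E,7S)-7-hydroxy-3,7-dimethyl-8-[(triethylsilyl)oxy]oct-2-enal; 10 allenylboronic acid pinacol ester
Product: 11 (4R,5E,10S)-6,10-dimethyl-11-[(triethylsilyl)oxy]undec-5-en-1-yne-4,10-diol
Conditions: (R)-TRIP [3,3′-bis(2,4,6-triisopropylphenyl)-1,1′-binaphthyl-2,2′-diyl hydrogen phosphate] (10 mol %), 4 Å molecular sieves, toluene, −20 °C; aqueous work-up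
Reagents that add atoms: none
Why: In this Brønsted-acid-catalysed asymmetric propargylation the chiral phosphoric acid activates the allenylboronate, which adds through a closed six-membered transition state with allenyl-to-propargyl transposition and sets C6; the catalyst antipode is chosen to give the 4R carbinol (the R acid is expected to do so by analogy with aryl aldehydes, to be confirmed by Mosher analysis).

Step 7
Reactants: 11 (4R,5E,10S)-6,10-dimethyl-11-[(triethylsilyl)oxy]undec-5-en-1-yne-4,10-diol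
Product: 12 (2S,6E,8R)-8-[(tert-butyldimethylsilyl)oxy]-2,6-dimethyl-1-[(triethylsilyl)oxy]undec-6-en-10-yn-2-ol
Conditions: TBSCl, imidazole, DMF, rt
Reagents that add atoms: tert-butylchlorodimethylsilane CC(C)(C)[Si](C)(C)Cl
Why: Standard silylation protects the secondary C6 alcohol, while the tertiary alcohol is too hindered to react with TBSCl/imidazole.

Step 8
Reactants: 12 (2S,6E,8R)-8-[(tert-butyldimethylsilyl)oxy]-2,6-dimethyl-1-[(triethylsilyl)oxy]undec-6-en-10-yn-2-ol; 13 allyl bromide
Product: 15 (2S,6E,8R,10Z)-8-[(tert-butyldimethylsilyl)oxy]-2,6-dimethyl-1-[(triethylsilyl)oxy]-10-[(trimethylsilyl)methyl]tetradeca-6,10,13-trien-2-ol, via alkenylcopper species 14 (not isolated)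
Conditions: Me3SiCH2MgCl (3 equiv), CuBr·SMe2 (3 equiv), Et2O/Me2S, −40 °C; 12, −40 °C → rt; then 13, −30 °C → rt
Reagents that add atoms: (trimethylsilyl)methylmagnesium chloride C[Si](C)(C)C[Mg]Cl
Why: Carbocupration adds the (trimethylsilyl)methylcopper reagent syn across the terminal alkyne (CH2SiMe3 to the internal carbon C8, copper to C9), and allylation of the alkenylcopper with retention should give the trisubstituted allylsilane with C7 and C11 trans; one equivalent of reagent is consumed by the tertiary hydroxyl.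

Step 9
Reactants: 15 (2S,6E,8R,10Z)-8-[(tert-butyldimethylsilyl)oxy]-2,6-dimethyl-1-[(triethylsilyl)oxy]-10-[(trimethylsilyl)methyl]tetradeca-6,10,13-trien-2-ol
Product: 16 (2S,6E,8R,10Z)-8-[(tert-butyldimethylsilyl)oxy]-2,6-dimethyl-10-[(trimethylsilyl)methyl]tetradeca-6,10,13-triene-1,2-diol
Conditions: PPTS (0.2 equiv), MeOH/CH2Cl2, 0 °C
Reagents that add atoms: none
Why: Mild acid methanolysis cleaves a primary TES ether much faster than a secondary TBS ether, and PPTS is too weak an acid to protodesilylate the allylsilane.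

Step 10
Reactants: 16 (2S,6E,8R,10Z)-8-[(tert-butyldimethylsilyl)oxy]-2,6-dimethyl-10-[(trimethylsilyl)methyl]tetradeca-6,10,13-triene-1,2-diol
Product: 18 (2S)-2-[(4E,6R,8Z)-6-[(tert-butyldimethylsilyl)oxy]-4-methyl-8-[(trimethylsilyl)methyl]dodeca-4,8,11-trien-1-yl]-2-methyloxirane, via primary tosylate 17 (not isolated)
Conditions: NaH (2.5 equiv), 1-(p-toluenesulfonyl)imidazole (1.1 equiv), THF, 0 °C → rt
Reagents that add atoms: none
Why: One-pot sulfonylation of the primary alkoxide and intramolecular Williamson closure by the tertiary alkoxide should give the 2,2-disubstituted oxirane with retention at C4, because the tertiary C–O bond is never broken.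

Step 11
Reactants: 18 (2S)-2-[(4E,6R,8Z)-6-[(tert-butyldimethylsilyl)oxy]-4-methyl-8-[(trimethylsilyl)methyl]dodeca-4,8,11-trien-1-yl]-2-methyloxirane
Product: 19 [(1S,4aS,5R,8R,8aS)-8-[(tert-butyldimethylsilyl)oxy]-1,4a-dimethyl-6-methylidene-5-(prop-2-en-1-yl)decahydronaphthalen-1-yl]methanol
Conditions: MeAlCl2 (2 equiv), CH2Cl2, −78 °C; then Et3N, MeOH; aq. Rochelle salt
Reagents that add atoms: none
Why: Coordination of MeAlCl2 to the oxirane oxygen triggers heterolysis of the tertiary C4–O bond with backside participation of the C5=C10 alkene (6-endo closure of ring A, inversion at C4); the tertiary C10 cation is then captured 6-endo by C9 of the allylsilane (ring B, the C9–C10 bond), and loss of silicon from the β-silyl cation at C8 leaves only the exocyclic C8=C17 alkene. The closest known reaction type is the Lewis-acid epoxide-initiated, allylsilane-terminated cation–olefin bicyclization of epoxy polyene silanes to labd-8(17)-enes; the extension here is a 2,2-disubstituted oxirane as initiator and a silyloxy stereocentre on the chain. C4 is set by stereospecific inversion of the (S)-oxirane (methyl axial, CH2O equatorial), C5 and C10 by anti addition across the E alkene in a chair–chair transition state (trans ring fusion), and C9 by the allylsilane geometry (C7 and C11 trans, so the allyl chain becomes equatorial). The absolute sense is fixed by C6: allylic 1,3-strain with the C10 methyl forces H6 to eclipse the alkene so that the silyloxy group becomes equatorial, and the (S)-oxirane is the matched partner because it places the CH2O–Al group equatorial in the same chair. The step needs ring closure to outpace hydride shift of the activated oxirane although the first alkene is inductively deactivated by the allylic oxygen; a silyl ether (weak donor, no neighbouring-group participation) and low temperature are chosen for this reason, and the terminal vinyl group should be inert.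

Step 12
Reactants: 19 [(1S,4aS,5R,8R,8aS)-8-[(tert-butyldimethylsilyl)oxy]-1,4a-dimethyl-6-methylidene-5-(prop-2-en-1-yl)decahydronaphthalen-1-yl]methanol
Product: 20 (1S,4aS,5R,8R,8aS)-8-[(tert-butyldimethylsilyl)oxy]-1,4a-dimethyl-6-methylidene-5-(prop-2-en-1-yl)decahydronaphthalene-1-carbaldehyde
Conditions: Dess–Martin periodinane, NaHCO3, CH2Cl2, 0 °C → rt
Reagents that add atoms: none
Why: Dess–Martin oxidation of the neopentyl primary alcohol under buffered conditions should leave both alkenes and the silyl ether untouched; C4 is quaternary, so nothing can epimerise.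

Step 13
Reactants: 20 (1S,4aS,5R,8R,8aS)-8-[(tert-butyldimethylsilyl)oxy]-1,4a-dimethyl-6-methylidene-5-(prop-2-en-1-yl)decahydronaphthalene-1-carbaldehyde
Product: 21 (1S,4aS,5R,8R,8aS)-8-[(tert-butyldimethylsilyl)oxy]-1,4a-dimethyl-6-methylidene-5-(prop-2-en-1-yl)decahydronaphthalene-1-carboxylic acid
Conditions: NaClO2, NaH2PO4, 2-methyl-2-butene (excess), t-BuOH/H2O, rt
Reagents that add atoms: sodium chlorite [Na+].[O-]Cl=O
Why: Pinnick oxidation converts the hindered aldehyde into the acid, with 2-methyl-2-butene scavenging hypochlorous acid so that the two alkenes survive.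

Step 14
Reactants: 21 (1S,4aS,5R,8R,8aS)-8-[(tert-butyldimethylsilyl)oxy]-1,4a-dimethyl-6-methylidene-5-(prop-2-en-1-yl)decahydronaphthalene-1-carboxylic acid
Product: 22 methyl (1S,4aS,5R,8R,8aS)-8-[(tert-butyldimethylsilyl)oxy]-1,4a-dimethyl-6-methylidene-5-(prop-2-en-1-yl)decahydronaphthalene-1-carboxylate
Conditions: Me3SiCHN2, MeOH/toluene, 0 °C
Reagents that add atoms: (trimethylsilyl)diazomethane C[Si](C)(C)C=[N+]=[N-]
Why: O-Methylation of the carboxylate by the diazoalkane is insensitive to the steric hindrance at the C4 carboxyl group.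

Step 15
Reactants: 22 methyl (1S,4aS,5R,8R,8aS)-8-[(tert-butyldimethylsilyl)oxy]-1,4a-dimethyl-6-methylidene-5-(prop-2-en-1-yl)decahydronaphthalene-1-carboxylate; 23 methacrolein
Product: 24 methyl (1S,4aS,5R,8R,8aS)-8-[(tert-butyldimethylsilyl)oxy]-1,4a-dimethyl-6-methylidene-5-[(2E)-3-methyl-4-oxobut-2-en-1-yl]decahydronaphthalene-1-carboxylate
Conditions: 23 (excess), second-generation Hoveyda–Grubbs catalyst (5 mol %), CH2Cl2, 40 °C
Reagents that add atoms: none
Why: In this olefin cross-metathesis the monosubstituted allyl alkene reacts with methacrolein while the hindered 1,1-disubstituted exocyclic alkene should be inert, and the trisubstituted enal is expected as the thermodynamically favoured E isomer.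

Step 16
Reactants: 24 methyl (1S,4aS,5R,8R,8aS)-8-[(tert-butyldimethylsilyl)oxy]-1,4a-dimethyl-6-methylidene-5-[(2E)-3-methyl-4-oxobut-2-en-1-yl]decahydronaphthalene-1-carboxylate
Product: 25 methyl (1S,4aS,5R,8R,8aS)-8-[(tert-butyldimethylsilyl)oxy]-1,4a-dimethyl-6-methylidene-5-[(2E)-3-methylpenta-2,4-dien-1-yl]decahydronaphthalene-1-carboxylate
Conditions: Ph3PCH3Br, KN(SiMe3)2, THF, −78 → 0 °C
Reagents that add atoms: methyltriphenylphosphonium bromide C[P+](c1ccccc1)(c1ccccc1)c1ccccc1.[Br-]
Why: Wittig methylenation of the enal with the non-stabilised ylide at low temperature should give the 1,3-diene without touching the hindered methyl ester or the E-trisubstituted alkene.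

Step 17
Reactants: 25 methyl (1S,4aS,5R,8R,8aS)-8-[(tert-butyldimethylsilyl)oxy]-1,4a-dimethyl-6-methylidene-5-[(2E)-3-methylpenta-2,4-dien-1-yl]decahydronaphthalene-1-carboxylate
Product: 26 methyl (1S,4aS,5R,8R,8aS)-8-hydroxy-1,4a-dimethyl-6-methylidene-5-[(2E)-3-methylpenta-2,4-dien-1-yl]decahydronaphthalene-1-carboxylate
Conditions: Bu4NF, AcOH (1:1), THF, rt → 40 °C
Reagents that add atoms: none
Why: Fluoride cleaves the secondary TBS ether, and the acetic acid buffer keeps the liberated C6 alkoxide from attacking the neighbouring C18 ester and spares the diene.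

Step 18
Reactants: 26 methyl (1S,4aS,5R,8R,8aS)-8-hydroxy-1,4a-dimethyl-6-methylidene-5-[(2E)-3-methylpenta-2,4-dien-1-yl]decahydronaphthalene-1-carboxylate
Product: 27 methyl (1S,4aS,5R,8R,8aS)-8-(acetyloxy)-1,4a-dimethyl-6-methylidene-5-[(2E)-3-methylpenta-2,4-dien-1-yl]decahydronaphthalene-1-carboxylate (target)
Conditions: Ac2O, DMAP (cat.), pyridine, rt
Reagents that add atoms: acetic anhydride CC(=O)OC(C)=O
Why: DMAP-catalysed acetylation of the equatorial secondary alcohol should give the target with no change at any stereocentre.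

**Compound list**
1 | (R)-2-methylglycidol, [(2R)-2-methyloxiran-2-yl]methanol | C[C@]1(CO1)CO | starting material
2 | triethyl{[(2S)-2-methyloxiran-2-yl]methoxy}silane | C[C@]1(CO1)CO[Si](CC)(CC)CC | intermediate
3 | (4-bromobut-1-yn-1-yl)trimethylsilane | C[Si](C)(C)C#CCCBr | starting material
4 | [4-(trimethylsilyl)but-3-yn-1-yl]magnesium bromide | C[Si](C)(C)C#CCC[Mg]Br | intermediate
5 | (2S)-2-methyl-1-[(triethylsilyl)oxy]-7-(trimethylsilyl)hept-6-yn-2-ol | C[Si](C)(C)C#CCCC[C@](C)(O)CO[Si](CC)(CC)CC | intermediate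
6 | (2S)-2-methyl-1-[(triethylsilyl)oxy]hept-6-yn-2-ol | C#CCCC[C@](C)(O)CO[Si](CC)(CC)CC | intermediate
7 | (E)-alkenyldimethylalane from 6 (tertiary oxygen as its dimethylaluminium alkoxide) | C[Al](C)/C=C(\C)CCC[C@](C)(O[Al](C)C)CO[Si](CC)(CC)CC | intermediate
8 | (2E,7S)-3,7-dimethyl-8-[(triethylsilyl)oxy]oct-2-ene-1,7-diol | OC/C=C(\C)CCC[C@](C)(O)CO[Si](CC)(CC)CC | intermediate
9 | (2E,7S)-7-hydroxy-3,7-dimethyl-8-[(triethylsilyl)oxy]oct-2-enal | O=C/C=C(\C)CCC[C@](C)(O)CO[Si](CC)(CC)CC | intermediate
10 | allenylboronic acid pinacol ester | C=C=CB1OC(C)(C)C(C)(C)O1 | starting material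
11 | (4R,5E,10S)-6,10-dimethyl-11-[(triethylsilyl)oxy]undec-5-en-1-yne-4,10-diol | C#CC[C@@H](O)/C=C(\C)CCC[C@](C)(O)CO[Si](CC)(CC)CC | intermediate
12 | (2S,6E,8R)-8-[(tert-butyldimethylsilyl)oxy]-2,6-dimethyl-1-[(triethylsilyl)oxy]undec-6-en-10-yn-2-ol | C#CC[C@@H](O[Si](C)(C)C(C)(C)C)/C=C(\C)CCC[C@](C)(O)CO[Si](CC)(CC)CC | intermediate
13 | allyl bromide | C=CCBr | starting material
14 | alkenylcopper species from 12 (copper on C9 trans to C7, tertiary oxygen as magnesium alkoxide) | [Cu]/C=C(C[Si](C)(C)C)/C[C@@H](O[Si](C)(C)C(C)(C)C)/C=C(\C)CCC[C@](C)(O[Mg]Cl)CO[Si](CC)(CC)CC | intermediate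
15 | (2S,6E,8R,10Z)-8-[(tert-butyldimethylsilyl)oxy]-2,6-dimethyl-1-[(triethylsilyl)oxy]-10-[(trimethylsilyl)methyl]tetradeca-6,10,13-trien-2-ol | C=CC/C=C(C[Si](C)(C)C)/C[C@@H](O[Si](C)(C)C(C)(C)C)/C=C(\C)CCC[C@](C)(O)CO[Si](CC)(CC)CC | intermediate
16 | (2S,6E,8R,10Z)-8-[(tert-butyldimethylsilyl)oxy]-2,6-dimethyl-10-[(trimethylsilyl)methyl]tetradeca-6,10,13-triene-1,2-diol | C=CC/C=C(C[Si](C)(C)C)/C[C@@H](O[Si](C)(C)C(C)(C)C)/C=C(\C)CCC[C@](C)(O)CO | intermediate
17 | primary 4-methylbenzenesulfonate of diol 16 | C=CC/C=C(C[Si](C)(C)C)/C[C@@H](O[Si](C)(C)C(C)(C)C)/C=C(\C)CCC[C@](C)(O)COS(=O)(=O)c1ccc(C)cc1 | intermediate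
18 | (2S)-2-[(4E,6R,8Z)-6-[(tert-butyldimethylsilyl)oxy]-4-methyl-8-[(trimethylsilyl)methyl]dodeca-4,8,11-trien-1-yl]-2-methyloxirane | C=CC/C=C(C[Si](C)(C)C)/C[C@@H](O[Si](C)(C)C(C)(C)C)/C=C(\C)CCC[C@@]1(C)CO1 | intermediate
19 | [(1S,4aS,5R,8R,8aS)-8-[(tert-butyldimethylsilyl)oxy]-1,4a-dimethyl-6-methylidene-5-(prop-2-en-1-yl)decahydronaphthalen-1-yl]methanol | C=CC[C@@H]1C(=C)C[C@@H](O[Si](C)(C)C(C)(C)C)[C@H]2[C@@]1(C)CCC[C@]2(C)CO | intermediate
20 | (1S,4aS,5R,8R,8aS)-8-[(tert-butyldimethylsilyl)oxy]-1,4a-dimethyl-6-methylidene-5-(prop-2-en-1-yl)decahydronaphthalene-1-carbaldehyde | C=CC[C@@H]1C(=C)C[C@@H](O[Si](C)(C)C(C)(C)C)[C@H]2[C@@]1(C)CCC[C@]2(C)C=O | intermediate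
21 | (1S,4aS,5R,8R,8aS)-8-[(tert-butyldimethylsilyl)oxy]-1,4a-dimethyl-6-methylidene-5-(prop-2-en-1-yl)decahydronaphthalene-1-carboxylic acid | C=CC[C@@H]1C(=C)C[C@@H](O[Si](C)(C)C(C)(C)C)[C@H]2[C@@]1(C)CCC[C@]2(C)C(=O)O | intermediate
22 | methyl (1S,4aS,5R,8R,8aS)-8-[(tert-butyldimethylsilyl)oxy]-1,4a-dimethyl-6-methylidene-5-(prop-2-en-1-yl)decahydronaphthalene-1-carboxylate | C=CC[C@@H]1C(=C)C[C@@H](O[Si](C)(C)C(C)(C)C)[C@H]2[C@@]1(C)CCC[C@]2(C)C(=O)OC | intermediate
23 | methacrolein | CC(=C)C=O | starting material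
24 | methyl (1S,4aS,5R,8R,8aS)-8-[(tert-butyldimethylsilyl)oxy]-1,4a-dimethyl-6-methylidene-5-[(2E)-3-methyl-4-oxobut-2-en-1-yl]decahydronaphthalene-1-carboxylate | O=C/C(C)=C/C[C@@H]1C(=C)C[C@@H](O[Si](C)(C)C(C)(C)C)[C@H]2[C@@]1(C)CCC[C@]2(C)C(=O)OC | intermediate
25 | methyl (1S,4aS,5R,8R,8aS)-8-[(tert-butyldimethylsilyl)oxy]-1,4a-dimethyl-6-methylidene-5-[(2E)-3-methylpenta-2,4-dien-1-yl]decahydronaphthalene-1-carboxylate | C=C/C(C)=C/C[C@@H]1C(=C)C[C@@H](O[Si](C)(C)C(C)(C)C)[C@H]2[C@@]1(C)CCC[C@]2(C)C(=O)OC | intermediate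
26 | methyl (1S,4aS,5R,8R,8aS)-8-hydroxy-1,4a-dimethyl-6-methylidene-5-[(2E)-3-methylpenta-2,4-dien-1-yl]decahydronaphthalene-1-carboxylate | C=C/C(C)=C/C[C@@H]1C(=C)C[C@@H](O)[C@H]2[C@@]1(C)CCC[C@]2(C)C(=O)OC | intermediate
27 | methyl (1S,4aS,5R,8R,8aS)-8-(acetyloxy)-1,4a-dimethyl-6-methylidene-5-[(2E)-3-methylpenta-2,4-dien-1-yl]decahydronaphthalene-1-carboxylate | C=C/C(C)=C/C[C@@H]1C(=C)C[C@@H](OC(C)=O)[C@H]2[C@@]1(C)CCC[C@]2(C)C(=O)OC | target

**Step count and risks**
Total steps: 18. Longest linear sequence: 18 steps (from 1).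

Most likely to fail, in this order:

Step 11 (bicyclization). The first alkene is deactivated by the allylic oxygen, so hydride shift of the activated oxirane (Meinwald-type rearrangement to the aldehyde), arrest after ring A, or protodesilylation could outrun the cascade. The fallback changes from the cationic to a radical manifold, which tolerates the allylic oxygen and needs no silicon. It sets out from alkyne 12. Zirconium-catalysed methylalumination (AlMe3, Cp2ZrCl2) gives the alkenylalane F1 (not isolated), which is allylated in the same flask with allyl bromide 13 and Pd(PPh3)4 to the methyl-terminated triene F2. PPTS/MeOH then gives the diol F3, and NaH with 1-(p-toluenesulfonyl)imidazole gives, through the tosylate F4 (not isolated), the oxirane F5. Cp2TiCl (trivalent titanium, made from Cp2TiCl2 and Mn dust in THF) opens F5 homolytically to the tertiary C4 radical, which should undergo the same two 6-endo closures. The tertiary C8 radical is trapped by a second Cp2TiCl and loses a β-hydride from the methyl group to give the exocyclic alkene, so the route is rejoined at alcohol 19. In this mode C4 is no longer set by inversion but by the chair preference for an equatorial CH2OTi group, so the C4 epimer must be expected as a by-product and removed at this stage.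

Step 8 (carbocupration and allylation). Addition of the α-silyl organocopper reagent could be slow or regiochemically imperfect, or the alkenylcopper could lose its geometry before allylation. The fallback sets out from alkyne 12 and returns at 15. Palladium-catalysed bromoallylation of the alkyne with allyl bromide 13 (PdBr2(PhCN)2; cis-bromopalladation, allyl insertion, β-bromide elimination) should give the (Z)-2-bromo-1,4-diene F6, with bromine on C8 and the allyl group on C9. Kumada coupling of F6 with Me3SiCH2MgCl and Pd(PPh3)4 (zerovalent palladium) then introduces the silylmethyl group with retention and gives 15.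

Step 6 (asymmetric propargylation). Enantiofacial control could be insufficient for a β,β-disubstituted enal, or the free tertiary hydroxyl could interfere with the boronate. The fallback sets out from enal 9 and returns at 11. Zinc-mediated Barbier propargylation with propargyl bromide gives the C4-epimeric alcohols F7, and buffered Dess–Martin oxidation gives the propargyl enone F8. Corey–Bakshi–Shibata reduction ((S)-2-methyl-CBS-oxazaborolidine, catecholborane, −78 °C) then differentiates the alkenyl (large) and propargyl (small) flanks and should give the 4R alcohol 11.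

**Further compounds**
F1 | step 11 | (E)-alkenyldimethylalane from 12 (aluminium on C9 trans to C7, tertiary oxygen as dimethylaluminium alkoxide) | C[Al](C)/C=C(C)/C[C@@H](O[Si](C)(C)C(C)(C)C)/C=C(\C)CCC[C@](C)(O[Al](C)C)CO[Si](CC)(CC)CC
F2 | step 11 | (2S,6E,8R,10E)-8-[(tert-butyldimethylsilyl)oxy]-2,6,10-trimethyl-1-[(triethylsilyl)oxy]tetradeca-6,10,13-trien-2-ol | C=CC/C=C(C)/C[C@@H](O[Si](C)(C)C(C)(C)C)/C=C(\C)CCC[C@](C)(O)CO[Si](CC)(CC)CC
F3 | step 11 | (2S,6E,8R,10E)-8-[(tert-butyldimethylsilyl)oxy]-2,6,10-trimethyltetradeca-6,10,13-triene-1,2-diol | C=CC/C=C(C)/C[C@@H](O[Si](C)(C)C(C)(C)C)/C=C(\C)CCC[C@](C)(O)CO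
F4 | step 11 | primary 4-methylbenzenesulfonate of diol F3 | C=CC/C=C(C)/C[C@@H](O[Si](C)(C)C(C)(C)C)/C=C(\C)CCC[C@](C)(O)COS(=O)(=O)c1ccc(C)cc1
F5 | step 11 | (2S)-2-[(4E,6R,8E)-6-[(tert-butyldimethylsilyl)oxy]-4,8-dimethyldodeca-4,8,11-trien-1-yl]-2-methyloxirane | C=CC/C=C(C)/C[C@@H](O[Si](C)(C)C(C)(C)C)/C=C(\C)CCC[C@@]1(C)CO1
F6 | step 8 | (2S,6E,8R,10Z)-10-bromo-8-[(tert-butyldimethylsilyl)oxy]-2,6-dimethyl-1-[(triethylsilyl)oxy]tetradeca-6,10,13-trien-2-ol | C=CC/C=C(Br)/C[C@@H](O[Si](C)(C)C(C)(C)C)/C=C(\C)CCC[C@](C)(O)CO[Si](CC)(CC)CC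
F7 | step 6 | (5E,10S)-6,10-dimethyl-11-[(triethylsilyl)oxy]undec-5-en-1-yne-4,10-diol, mixture of C4 epimers | C#CCC(O)/C=C(\C)CCC[C@](C)(O)CO[Si](CC)(CC)CC
F8 | step 6 | (5E,10S)-10-hydroxy-6,10-dimethyl-11-[(triethylsilyl)oxy]undec-5-en-1-yn-4-one | C#CCC(=O)/C=C(\C)CCC[C@](C)(O)CO[Si](CC)(CC)CC
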